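**Retrosynthetic overview**
1. 16 ⇐ 15: reductive removal of a phenylsulfonyl group at ring C-2 (numbering used throughout: C-1 carries the side chain, C-15 is the carbinol carbon).
2. 15 ⇐ 14: the 14-membered carbocycle (the only lasting ring, formed second) is closed by attack of the C-2 sulfonyl carbanion on C-1 of an (R,R)-epoxide; C-1 is set by inversion and the epoxide C-15–O bond survives as the tertiary alcohol.
3. 14 ⇐ 4 + 11: C-8–C-9 bond by hydroboration/B-alkyl Suzuki coupling, then ester reduction to the CH2OH group.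
4. 4 ⇐ 1 ((E,E)-farnesol): the oxirane (formed first) comes from a hydroxyl-anchored, site- and enantioselective epoxidation of the 6,7-alkene, the stereo-defining C–O bond formation (new method), followed by oxidation and methylenation.
5. 11 ⇐ 5 (nerol): sulfone formation, selective ozonolysis, Z-selective iodo-olefination.

Assumption: (2E,6E)-farnesol and nerol are bought as single geometric isomers, and a two-stage one-pot operation with an unpurified intermediate counts as one step.

**Route**

Step 1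
Reactants: 1 (2E,6E)-3,7,11-trimethyldodeca-2,6,10-trien-1-ol [(E,E)-farnesol]
Product: 2 (2E)-3-methyl-5-[(2R,3R)-3-methyl-3-(4-methylpent-3-en-1-yl)oxiran-2-yl]pent-2-en-1-ol [(6R,7R)-6,7-epoxyfarnesol]
Conditions: catalyst K [2,2'-dimethoxy-3,3'-bis(3-(trifluoroacetyl)phenyl)-1,1'-binaphthyl, one atropisomer] (10 mol %), Bu4NHSO5 (1.05 equiv), NaHCO3, 4 Å MS, MeCN–CH2Cl2, −20 °C
Reagents that add atoms: tetrabutylammonium peroxymonosulfate, CCCC[N+](CCCC)(CCCC)CCCC.OOS(=O)(=O)[O-]
Why: Proposed new method: one trifluoromethyl ketone of the C2-symmetric catalyst binds the primary alcohol of 1 reversibly as a hemiketal while the other is turned by peroxymonosulfate into a dioxirane, so oxygen is delivered intramolecularly through a spiro transition state to the 6,7-alkene (the allylic 2,3-alkene is too close to the anchor to reach the dioxirane, the 10,11-alkene needs a larger, entropically costlier cycle and meets the naphthyl wall), the biaryl axis selecting the alkene face and thereby fixing C-15 directly and C-1 through the later invertive opening (the atropisomer giving the 6R,7R sense is chosen in the first screen, both being made from (R)- or (S)-BINOL); closest known reaction types are ketone-catalysed dioxirane asymmetric epoxidation and hydroxyl-directed epoxidation by aspartyl-peptide peracids.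

Step 2
Reactants: 2 (6R,7R)-6,7-epoxyfarnesol
Product: 4 (2R,3R)-2-methyl-3-[(3E)-3-methylhexa-3,5-dien-1-yl]-2-(4-methylpent-3-en-1-yl)oxirane, via epoxy enal 3 (not isolated)
Conditions: MnO2, CH2Cl2, 25 °C, filter; then Ph3PCH3Br, KN(SiMe3)2, THF, −78 → 0 °C
Reagents that add atoms: methyltriphenylphosphonium bromide, C[P+](c1ccccc1)(c1ccccc1)c1ccccc1.[Br-]
Why: MnO2 oxidises only the allylic alcohol with retention of the 2E geometry and Wittig methylenation of the crude enal gives the terminal diene without touching the trisubstituted epoxide, so both stereocentres pass unchanged (allylic oxidation, then Wittig olefination).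

Step 3
Reactants: 5 nerol [(2Z)-3,7-dimethylocta-2,6-dien-1-ol]
Product: 7 {[(2Z)-3,7-dimethylocta-2,6-dien-1-yl]sulfonyl}benzene (neryl phenyl sulfone), via neryl bromide 6 (not isolated)
Conditions: PBr3, Et2O, −10 °C; then PhSO2Na, DMF, 25 °C
Reagents that add atoms: sodium benzenesulfinate, [Na+].[O-]S(=O)c1ccccc1; phosphorus tribromide, BrP(Br)Br (its bromine stays only in 6)
Why: Low-temperature bromination of the allylic alcohol and SN2 S-alkylation of the sulfinate both keep the Z alkene (allylic bromination, then sulfinate alkylation).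

Step 4
Reactants: 7 neryl phenyl sulfone
Product: 8 (4Z)-4-methyl-6-(phenylsulfonyl)hex-4-enal
Conditions: O3 (1.0 equiv, Sudan red endpoint), CH2Cl2, −78 °C; then PPh3
Reagents that add atoms: ozone, [O-][O+]=O
Why: Ozone attacks the electron-rich terminal trisubstituted alkene much faster than the alkene deactivated by the allylic sulfonyl group, so one equivalent cleaves only the isopropylidene end (chemoselective ozonolysis, reductive work-up).

Step 5
Reactants: 8 (4Z)-4-methyl-6-(phenylsulfonyl)hex-4-enal; 9 ethyl (triphenyl-λ5-phosphanylidene)acetate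
Product: 11 ethyl (2Z,6Z)-2-iodo-6-methyl-8-(phenylsulfonyl)octa-2,6-dienoate, via iodo ylide 10 (not isolated)
Conditions: 9, N-iodosuccinimide, CH2Cl2, −20 °C; then 8, −20 → 25 °C
Reagents that add atoms: N-iodosuccinimide, O=C1CCC(=O)N1I
Why: Iodination of the stabilised ylide gives the iodo ylide, whose Wittig reaction with the aliphatic aldehyde puts the ester trans to the chain (Z-iodoenoate), the geometry that later places C-9 cis to C-6 and the CH2OH trans to C-6 (Wittig olefination with an α-halo stabilised ylide).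

Step 6
Reactants: 4 epoxy diene; 11 (Z)-iodoenoate
Product: 13 ethyl (2E,6Z)-6-methyl-2-{(3E)-4-methyl-6-[(2R,3R)-3-methyl-3-(4-methylpent-3-en-1-yl)oxiran-2-yl]hex-3-en-1-yl}-8-(phenylsulfonyl)octa-2,6-dienoate, via alkylborane 12 (not isolated)
Conditions: 4, 9-BBN, THF, 0 → 25 °C; then 11, Pd(dppf)Cl2 (5 mol %), AsPh3, Cs2CO3, DMF–H2O, 25 °C
Reagents that add atoms: 9-borabicyclo[3.3.1]nonane, B1C2CCCC1CCC2 (its boron stays only in 12)
Why: 9-BBN adds only to the terminal CH2 of the diene (trisubstituted alkenes and the epoxide are untouched) and the primary alkylborane couples with the vinyl iodide with retention of alkene geometry, forming the C-8–C-9 bond (hydroboration, then B-alkyl Suzuki–Miyaura coupling).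

Step 7
Reactants: 13 coupled ester
Product: 14 (2E,6Z)-6-methyl-2-{(3E)-4-methyl-6-[(2R,3R)-3-methyl-3-(4-methylpent-3-en-1-yl)oxiran-2-yl]hex-3-en-1-yl}-8-(phenylsulfonyl)octa-2,6-dien-1-ol
Conditions: i-Bu2AlH (2.5 equiv), CH2Cl2, −78 °C
Reagents that add atoms: none
Why: 1,2-Reduction of the enoate at −78 °C leaves the trisubstituted epoxide, the sulfone and all alkene geometries intact, and it removes the Michael acceptor that would otherwise trap the C-2 carbanion in a six-membered ring (ester reduction with an aluminium hydride).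

Step 8
Reactants: 14 epoxy sulfone alcohol
Product: 15 (2R)-2-[(1S,3Z,7E,11E)-8-(hydroxymethyl)-4,12-dimethyl-2-(phenylsulfonyl)cyclotetradeca-3,7,11-trien-1-yl]-6-methylhept-5-en-2-ol (both epimers at ring C-2)
Conditions: n-BuLi (2.1 equiv), DABCO, THF (0.003 M), −78 → 25 °C; then H2O
Reagents that add atoms: none
Why: After deprotonation of the hydroxyl, the lithiated allylic sulfone attacks its α-carbon onto the less substituted epoxide carbon C-1 in a 14-exo SN2 opening, so C-1 is set by inversion while the C-15–O bond from step 1 becomes the tertiary alcohol with retention (carbanion–epoxide macrocyclisation of the kind established with phenylthio-stabilised carbanions for cembranoid rings; the 1S descriptor only reflects the sulfur substituent).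

Step 9
Reactants: 15 macrocyclic hydroxy sulfone
Product: 16 (2R)-2-[(1R,3Z,7E,11E)-8-(hydroxymethyl)-4,12-dimethylcyclotetradeca-3,7,11-trien-1-yl]-6-methylhept-5-en-2-ol (target)
Conditions: PdCl2(dppp) (10 mol %), LiBHEt3 (5 equiv), THF, 0 → 25 °C; then H2O
Reagents that add atoms: none
Why: Zerovalent palladium formed in situ ionises the allylic sulfone and hydride is delivered to the less substituted allyl terminus C-2, so the 3Z trisubstituted alkene stays in place and no stereocentre is touched (palladium-catalysed reductive desulfonylation of an allylic sulfone).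

**Compound list**
1 | (2E,6E)-3,7,11-trimethyldodeca-2,6,10-trien-1-ol, (E,E)-farnesol | CC(C)=CCC/C(C)=C/CC/C(C)=C/CO | starting material
2 | (2E)-3-methyl-5-[(2R,3R)-3-methyl-3-(4-methylpent-3-en-1-yl)oxiran-2-yl]pent-2-en-1-ol | OC/C=C(\C)CC[C@H]1O[C@]1(C)CCC=C(C)C | intermediate
3 | (2E)-3-methyl-5-[(2R,3R)-3-methyl-3-(4-methylpent-3-en-1-yl)oxiran-2-yl]pent-2-enal | O=C/C=C(\C)CC[C@H]1O[C@]1(C)CCC=C(C)C | intermediate
4 | (2R,3R)-2-methyl-3-[(3E)-3-methylhexa-3,5-dien-1-yl]-2-(4-methylpent-3-en-1-yl)oxirane | C=C/C=C(\C)CC[C@H]1O[C@]1(C)CCC=C(C)C | intermediate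
5 | nerol, (2Z)-3,7-dimethylocta-2,6-dien-1-ol | CC(C)=CCC/C(C)=C\CO | starting material
6 | neryl bromide, (2Z)-1-bromo-3,7-dimethylocta-2,6-diene | CC(C)=CCC/C(C)=C\CBr | intermediate
7 | {[(2Z)-3,7-dimethylocta-2,6-dien-1-yl]sulfonyl}benzene | CC(C)=CCC/C(C)=C\CS(=O)(=O)c1ccccc1 | intermediate
8 | (4Z)-4-methyl-6-(phenylsulfonyl)hex-4-enal | O=CCC/C(C)=C\CS(=O)(=O)c1ccccc1 | intermediate
9 | ethyl (triphenyl-λ5-phosphanylidene)acetate | CCOC(=O)C=P(c1ccccc1)(c1ccccc1)c1ccccc1 | starting material
10 | ethyl iodo(triphenyl-λ5-phosphanylidene)acetate | CCOC(=O)C(I)=P(c1ccccc1)(c1ccccc1)c1ccccc1 | intermediate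
11 | ethyl (2Z,6Z)-2-iodo-6-methyl-8-(phenylsulfonyl)octa-2,6-dienoate | CCOC(=O)/C(I)=C/CC/C(C)=C\CS(=O)(=O)c1ccccc1 | intermediate
12 | 9-{(3E)-4-methyl-6-[(2R,3R)-3-methyl-3-(4-methylpent-3-en-1-yl)oxiran-2-yl]hex-3-en-1-yl}-9-borabicyclo[3.3.1]nonane | C(C/C=C(\C)CC[C@H]3O[C@]3(C)CCC=C(C)C)B1C2CCCC1CCC2 | intermediate
13 | ethyl (2E,6Z)-6-methyl-2-{(3E)-4-methyl-6-[(2R,3R)-3-methyl-3-(4-methylpent-3-en-1-yl)oxiran-2-yl]hex-3-en-1-yl}-8-(phenylsulfonyl)octa-2,6-dienoate | CCOC(=O)/C(=C/CC/C(C)=C\CS(=O)(=O)c1ccccc1)CC/C=C(\C)CC[C@H]1O[C@]1(C)CCC=C(C)C | intermediate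
14 | (2E,6Z)-6-methyl-2-{(3E)-4-methyl-6-[(2R,3R)-3-methyl-3-(4-methylpent-3-en-1-yl)oxiran-2-yl]hex-3-en-1-yl}-8-(phenylsulfonyl)octa-2,6-dien-1-ol | OC/C(=C/CC/C(C)=C\CS(=O)(=O)c1ccccc1)CC/C=C(\C)CC[C@H]1O[C@]1(C)CCC=C(C)C | intermediate
15 | (2R)-2-[(1S,3Z,7E,11E)-8-(hydroxymethyl)-4,12-dimethyl-2-(phenylsulfonyl)cyclotetradeca-3,7,11-trien-1-yl]-6-methylhept-5-en-2-ol, both C-2 epimers | CC(C)=CCC[C@@](C)(O)[C@H]1C(S(=O)(=O)c2ccccc2)/C=C(/C)CC/C=C(/CO)CC/C=C(\C)CC1 | intermediate
16 | (2R)-2-[(1R,3Z,7E,11E)-8-(hydroxymethyl)-4,12-dimethylcyclotetradeca-3,7,11-trien-1-yl]-6-methylhept-5-en-2-ol | CC(C)=CCC[C@@](C)(O)[C@H]1C/C=C(/C)CC/C=C(/CO)CC/C=C(\C)CC1 | target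

**Totals and risks**
Total step count: 9. Longest linear sequence: 7 steps (5 → 7 → 8 → 11 → 13 → 14 → 15 → 16; steps 3 to 9).

Three steps most likely to fail:

Step 1 (the new epoxidation). Site selectivity against the 10,11-alkene and the level of enantiocontrol are unproven. The fallback uses known chemistry, sets out from 1 and comes back at 2. Acetylate 1 (Ac2O, pyridine) to (2E,6E)-farnesyl acetate F1. Epoxidise F1 with the D-fructose-derived ketone 1,2:4,5-di-O-isopropylidene-β-D-erythro-2,3-hexodiulo-2,6-pyranose and a substoichiometric charge of KHSO5 (buffered MeCN–dimethoxymethane–H2O, 0 °C). This dioxirane leaves the alkene deactivated by the allylic ester untouched and is reported to give R,R-epoxides from E-trisubstituted alkenes in high ee (the enantiomeric ketone would be used if the opposite sense were found). It does not tell the 6,7- from the 10,11-alkene, so (6R,7R)-6,7-epoxyfarnesyl acetate F2 is separated by chromatography from its regioisomer and unreacted F1 is recycled. K2CO3 in MeOH then gives 2. Site control is given up, at a cost in yield, while enantiocontrol rests on an established reagent.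

Step 8 (macrocyclisation). A sulfonyl carbanion is a weaker nucleophile than the phenylthio carbanions used before for this ring closure, and the epoxide carbon is hindered. The fallback sets out from 8 and 4 and comes back at 15; the epoxide is opened intermolecularly with excess nucleophile and the ring is closed by cross-coupling instead. Protect 8 (HC(OMe)3, TsOH, MeOH) as the sulfone dimethyl acetal F6. Lithiate F6 (n-BuLi, THF–DMPU, 2 to 3 equiv) and add 4 to give the acyclic hydroxy sulfone acetal F7, with C-1 set by inversion. Mild aqueous acid gives the hydroxy sulfone aldehyde F8. Olefination with iodo ylide 10 gives the acyclic iodoenoate F9. Hydroboration of the diene terminus with 9-BBN and intramolecular B-alkyl Suzuki coupling at high dilution (Pd(dppf)Cl2, AsPh3, Cs2CO3) gives the macrocyclic ester F10. Reduction with i-Bu2AlH gives 15.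

Step 5 (iodo-olefination). The Z/E ratio with an aliphatic aldehyde is the least predictable of the conventional steps, and it fixes the C-7–C-8 geometry. The fallback sets out from 8 and comes back at 14, replacing steps 5 to 7. Homologate 8 with (triphenyl-λ5-phosphanylidene)acetaldehyde to the enal (2E,6Z)-6-methyl-8-(phenylsulfonyl)octa-2,6-dienal F3. α-Iodinate it by amine-mediated addition–elimination (I2, DMAP, K2CO3, THF–H2O), which gives the thermodynamic iodoenal (2Z,6Z)-2-iodo-6-methyl-8-(phenylsulfonyl)octa-2,6-dienal F4. Couple F4 with borane 12 under the step 6 conditions to the coupled enal F5. Luche reduction (NaBH4, CeCl3·7H2O, MeOH, −78 °C) gives 14.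

**Further compounds**
F1 | step 1 | (2E,6E)-farnesyl acetate | CC(=O)OC/C=C(\C)CC/C=C(\C)CCC=C(C)C
F2 | step 1 | (6R,7R)-6,7-epoxyfarnesyl acetate | CC(=O)OC/C=C(\C)CC[C@H]1O[C@]1(C)CCC=C(C)C
F3 | step 5 | (2E,6Z)-6-methyl-8-(phenylsulfonyl)octa-2,6-dienal | O=C/C=C/CC/C(C)=C\CS(=O)(=O)c1ccccc1
F4 | step 5 | (2Z,6Z)-2-iodo-6-methyl-8-(phenylsulfonyl)octa-2,6-dienal | O=C/C(I)=C/CC/C(C)=C\CS(=O)(=O)c1ccccc1
F5 | step 5 | (2E,6Z)-6-methyl-2-{(3E)-4-methyl-6-[(2R,3R)-3-methyl-3-(4-methylpent-3-en-1-yl)oxiran-2-yl]hex-3-en-1-yl}-8-(phenylsulfonyl)octa-2,6-dienal | O=C/C(=C/CC/C(C)=C\CS(=O)(=O)c1ccccc1)CC/C=C(\C)CC[C@H]1O[C@]1(C)CCC=C(C)C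
F6 | step 8 | {[(2Z)-6,6-dimethoxy-3-methylhex-2-en-1-yl]sulfonyl}benzene | COC(OC)CC/C(C)=C\CS(=O)(=O)c1ccccc1
F7 | step 8 | (6R,7S,9Z)-13,13-dimethoxy-2,6,10-trimethyl-7-[(3E)-3-methylhexa-3,5-dien-1-yl]-8-(phenylsulfonyl)trideca-2,9-dien-6-ol, both C-8 epimers | CC(C)=CCC[C@@](C)(O)[C@H](CC/C(C)=C/C=C)C(S(=O)(=O)c1ccccc1)/C=C(C)\CCC(OC)OC
F8 | step 8 | (4Z,7S,8R)-8-hydroxy-4,8,12-trimethyl-7-[(3E)-3-methylhexa-3,5-dien-1-yl]-6-(phenylsulfonyl)trideca-4,11-dienal, both C-6 epimers | CC(C)=CCC[C@@](C)(O)[C@H](CC/C(C)=C/C=C)C(S(=O)(=O)c1ccccc1)/C=C(C)\CCC=O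
F9 | step 8 | ethyl (2Z,6Z,9S,10R)-10-hydroxy-2-iodo-6,10,14-trimethyl-9-[(3E)-3-methylhexa-3,5-dien-1-yl]-8-(phenylsulfonyl)pentadeca-2,6,13-trienoate, both C-8 epimers | CC(C)=CCC[C@@](C)(O)[C@H](CC/C(C)=C/C=C)C(S(=O)(=O)c1ccccc1)/C=C(C)\CC/C=C(\I)C(=O)OCC
F10 | step 8 | ethyl ester analogue of 15 (CO2Et in place of CH2OH at ring C-8, same ring, alkene geometries and stereocentres) | CC(C)=CCC[C@@](C)(O)[C@H]1C(S(=O)(=O)c2ccccc2)/C=C(/C)CC/C=C(/C(=O)OCC)CC/C=C(\C)CC1
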